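| setting | spring | winter | dusk | summer | Tuesday's | Thursday's | Sunday's | Friday's |
|---|---|---|---|---|---|---|---|---|
| substrate | 0.30 M | 0.15 M | 0.60 M | 0.30 M | 0.30 M (fed, over 4.80 min) | 0.30 M | 0.30 M | 0.30 M |
| coupling partner | 0.36 M | 0.36 M | 0.36 M | 0.36 M | 0.360 M | 0.360 M (fed, over 4.80 min) | 0.360 M | 0.360 M |
| precatalyst | 0.69 mM | 0.69 mM | 0.69 mM | 0.34 mM | 0.69 mM | 0.69 mM | 0.69 mM | 0.69 mM |
| remark | run made earlier | run made earlier | run made earlier | run made earlier | all but substrate at the start; substrate goes in evenly over 4.80 min, the run ends at 6.0 min | all but coupling partner at the start; coupling partner goes in evenly over 4.80 min, the run ends at 6.0 min | everything together in a closed stirred flask, run for 6.0 min | a single well-mixed tank run continuously and read at steady state, 6.0 min in it on average |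
| time |  |  |  |  | 6.0 min | 6.0 min | 6.0 min |  |

| run | time / min | product / % |
|---|---|---|
| spring | 0.500 | 2 |
| spring | 1.00 | 16 |
| spring | 1.50 | 27 |
| spring | 2.00 | 36 |
| spring | 2.50 | 45 |
| spring | 3.00 | 58 |
| spring | 4.00 | 74 |
| winter | 0.500 | 13 |
| winter | 1.00 | 31 |
| winter | 1.50 | 48 |
| winter | 2.00 | 70 |
| winter | 2.50 | 81 |
| winter | 3.00 | 90 |
| winter | 4.00 | 99 |
| dusk | 0.250 | 2 |
| dusk | 0.417 | 1 |
| dusk | 0.667 | 2 |
| dusk | 1.00 | 6 |
| dusk | 1.50 | 13 |
| dusk | 2.50 | 26 |
| dusk | 4.00 | 36 |
| summer | 0.333 | 3 |
| summer | 0.833 | 3 |
| summer | 1.50 | 11 |
| summer | 2.50 | 25 |
| summer | 4.00 | 47 |

(standard deviation of a reading: 2 percentage points)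

- the stated concentrations are those of everything mixed, before any reaction; amounts are the same in each set-up
- the feed brings no volume worth counting
- the earlier runs were made in a closed, stirred flask

1. the set-up with the highest amount of product at the outlet or at the end, in percent of the substrate put in ("none" if the first two lie within 2 percentage points) (Tuesday's / Thursday's / Sunday's / Friday's / none)
2. amount of product at the outlet or at the end, in percent of the substrate put in, Tuesday's
3. amount of product at the outlet or at the end, in percent of the substrate put in, Thursday's
4. amount of product at the outlet or at the end, in percent of the substrate put in, Sunday's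
5. amount of product at the outlet or at the end, in percent of the substrate put in, Friday's

- Follow the partner. I assume one coupling partner molecule goes into each product molecule, so every reading also gives [coupling partner], and I define the capture rate, the chance per minute that one partner molecule is taken by the catalyst, as the logarithm of the fall in [coupling partner] divided by the time of that fall, a pseudo-first-order constant, which I read from the spring run between 1.00 min and 3.00 min as 0.259 /min.
- My first doubt is that this rate belongs to the spring run and no other, but the dusk run, with twice the substrate, reads 0.269 /min, close to the spring reading.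
- My second doubt stands, since the winter run, with thin substrate, reads a lower 0.193 /min, so for flasks kept thin in substrate I take the mean, 0.226 /min.
- My third doubt is the slow start, and running the spring capture back from its reading at 1.00 min puts an apparent delay of 0.447 min at the start of that run.
- In Sunday's flask a partner molecule faces capture for 6.0 min less that delay, which gives me 91.5 % product.
- Tuesday's flask, thin in substrate, has the same clock at the mean rate, and I reckon 85.7 %.
- In Thursday's flask each partner molecule arrives at some moment of the feed, so I average its survival over those moments, which gives 69.6 % with the delay left out of the reckoning.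
- In Friday's tank a partner molecule stands at a fork, captured at the mean rate or washed out at one chance per 6.0 min on average, so its chance of capture is 57.5 %, and I reckon 69.0 % product.
- The forecast, which reads “near-zero-order kinetics with an induction period”, names Sunday's and gives 87 %, 65 %, 95 % and 77 % for Tuesday's, Thursday's, Sunday's and Friday's.
- The flasks give 84.0 %, 68.1 %, 92.3 % and 70.1 % in that order, with Sunday's highest.

    catalyst intermediate B → free catalyst + product (k = 7.90 /s)
    coupling partner + precatalyst → free catalyst + spent reagent (k = 0.100 /M/s)
    substrate + catalyst intermediate A ⇌ catalyst intermediate B (K = 9.50 /M, k = 800 /M/s)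
    coupling partner + free catalyst → catalyst intermediate A (k = 9.50 /M/s)

- Friday's tank holds 0.149 M of coupling partner, so 58.6 % of the partner was captured, a capture rate of 0.236 /min. For a neighbour of Sunday's flask, charged with 0.75 M of substrate, I reckon from the spring capture rate and delay that 23.7 % of its partner stays and 36.6 % product forms, and that neighbour shows 17.6 % of its partner left and 39.5 % product.

(The earlier runs and the new flask are calculated for substances that don't exist, noise included.)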